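**Retrosynthetic overview**
- The two halves are the same 5,7-dihydroxychromone joined C8–C8''. They differ at one atom: O4' on ring B of unit 1 is a methyl ether, O4''' on ring B'' (C1'''–C6''') of unit 2 is a free phenol. Ring B'' can therefore be made last, born as a para-phenol.
- Last disconnections: the four benzyl ethers, then ring B'' by (4+2) addition of Danishefsky's diene to a C2''-ethynyl group (bonds C1'''–C6''' and C2'''–C3''') with loss of methanol.
- The ethynylchromone comes from the chromone-2''-carboxylate (ring C'' closed by oxalate Claisen condensation and cyclodehydration) by reduction, oxidation and one-carbon homologation.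
- The C8–C8'' bond comes from a Suzuki coupling of an acacetin-derived 8-boronate with 3'-iodo-4',6'-di-O-benzylphloroacetophenone.
- Ring order: rings A, C, B (acacetin) and ring A'' (phloroacetophenone) are bought, then biaryl, then ring C'', then ring B''.

Key step: step 11

Remark: the target has no stereocentre and its SMILES gives no descriptor for the hindered C8–C8'' axis, so the route is planned without atroposelection (racemic axis).

**Step 1**
Reactants: 1 acacetin
Product: 2 5,7-bis(benzyloxy)-4'-methoxyflavone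
Conditions: BnBr (3 equiv), K2CO3, DMF, 80 °C
Reagents that add atoms: benzyl bromide, BrCc1ccccc1
Why: Williamson ether synthesis; excess bromide and heat should also alkylate the chelated 5-OH, while the methyl ether and the pyranone are inert.

**Step 2**
Reactants: 2 5,7-bis(benzyloxy)-4'-methoxyflavone
Product: 3 5,7-bis(benzyloxy)-8-iodo-4'-methoxyflavone
Conditions: NIS, TFA (cat.), MeCN/CH2Cl2, 0 to 23 °C
Reagents that add atoms: N-iodosuccinimide, O=C1CCC(=O)N1I
Why: Electrophilic aromatic iodination, which in 5-O-alkylated 5,7-dioxygenated flavones goes to C8 (C6 lies between two benzyloxy groups and the anisyl ring B is far less activated).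

**Step 3**
Reactants: 3 5,7-bis(benzyloxy)-8-iodo-4'-methoxyflavone
Product: 4 5,7-bis(benzyloxy)-4'-methoxy-8-(4,4,5,5-tetramethyl-1,3,2-dioxaborolan-2-yl)flavone
Conditions: B2pin2, PdCl2(dppf) (5 mol %), KOAc, 1,4-dioxane, 90 °C
Reagents that add atoms: bis(pinacolato)diboron, CC1(C)OB(OC1(C)C)B1OC(C)(C)C(C)(C)O1
Why: Miyaura borylation of an aryl iodide; the weak acetate base should suppress homocoupling and the flavone carbonyl is tolerated, as for known flavone 8-boronates.

**Step 4**
Reactants: 5 2',4',6'-trihydroxyacetophenone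
Product: 6 4',6'-bis(benzyloxy)-2'-hydroxyacetophenone
Conditions: BnBr (2.1 equiv), K2CO3, DMF, 23 °C
Reagents that add atoms: benzyl bromide, BrCc1ccccc1
Why: Williamson ether synthesis that should stop at the dibenzyl ether, because the remaining hydroxyl is hydrogen-bonded to the acetyl group and is the least nucleophilic.

**Step 5**
Reactants: 6 4',6'-bis(benzyloxy)-2'-hydroxyacetophenone
Product: 7 4',6'-bis(benzyloxy)-2'-hydroxy-3'-iodoacetophenone
Conditions: NIS, p-TsOH·H2O (cat.), MeCN, 0 to 23 °C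
Reagents that add atoms: N-iodosuccinimide, O=C1CCC(=O)N1I
Why: Electrophilic aromatic iodination ortho to the free phenol; C3' (between OH and OBn) should be preferred over C5' (between two benzyloxy groups), as with the corresponding dimethyl ether.

**Step 6**
Reactants: 4 5,7-bis(benzyloxy)-4'-methoxy-8-(4,4,5,5-tetramethyl-1,3,2-dioxaborolan-2-yl)flavone; 7 4',6'-bis(benzyloxy)-2'-hydroxy-3'-iodoacetophenone
Product: 8 8-[3-acetyl-4,6-bis(benzyloxy)-2-hydroxyphenyl]-5,7-bis(benzyloxy)-4'-methoxyflavone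
Conditions: Pd(OAc)2 (5 mol %), SPhos (10 mol %), K3PO4, toluene/H2O (10:1), 100 °C
Reagents that add atoms: none
Why: Suzuki–Miyaura coupling (oxidative addition of the iodide to zerovalent palladium, transmetalation, reductive elimination); the bulky dialkylbiarylphosphine is the ligand type that should allow tetra-ortho-oxygenated biaryls, and the free phenoxide next to iodine is tolerated and saves a protecting group.

**Step 7**
Reactants: 8 8-[3-acetyl-4,6-bis(benzyloxy)-2-hydroxyphenyl]-5,7-bis(benzyloxy)-4'-methoxyflavone; 9 diethyl oxalate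
Product: 11 ethyl 5,7-bis(benzyloxy)-8-[5,7-bis(benzyloxy)-2-(4-methoxyphenyl)-4-oxo-4H-chromen-8-yl]-4-oxo-4H-chromene-2-carboxylate, via aryl dioxobutanoate 10 (not isolated)
Conditions: LiN(SiMe3)2 (3.5 equiv), THF, −78 °C; 9, −78 to 23 °C; aq. HCl quench; then p-TsOH·H2O (cat.), toluene/EtOH, 80 °C
Reagents that add atoms: diethyl oxalate (9), CCOC(=O)C(=O)OCC
Why: Crossed Claisen condensation of the phenoxide–enolate dianion with the non-enolisable oxalate, then acid-catalysed cyclodehydration of the 2-hydroxyaryl diketoester (classical chromone-2-carboxylate synthesis); the non-nucleophilic amide base should leave the flavone ring of unit 1 closed.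

**Step 8**
Reactants: 11 ethyl chromone-2''-carboxylate
Product: 12 5,7-bis(benzyloxy)-8-[5,7-bis(benzyloxy)-2-(hydroxymethyl)-4-oxo-4H-chromen-8-yl]-4'-methoxyflavone
Conditions: NaBH4, THF/MeOH, 0 °C
Reagents that add atoms: none
Why: Chemoselective borohydride reduction; the ester on the electron-poor C2'' is activated and should be reduced at 0 °C while the two vinylogous-ester pyranone carbonyls stay untouched, as with ethyl chromone-2-carboxylate itself.

**Step 9**
Reactants: 12 2''-(hydroxymethyl)chromone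
Product: 13 5,7-bis(benzyloxy)-8-[5,7-bis(benzyloxy)-2-formyl-4-oxo-4H-chromen-8-yl]-4'-methoxyflavone
Conditions: Dess–Martin periodinane, CH2Cl2, 23 °C
Reagents that add atoms: none
Why: Dess–Martin oxidation of a primary allylic-type alcohol to the aldehyde under neutral conditions, without over-oxidation or harm to benzyl ethers.

**Step 10**
Reactants: 13 2''-formylchromone
Product: 14 5,7-bis(benzyloxy)-8-[5,7-bis(benzyloxy)-2-ethynyl-4-oxo-4H-chromen-8-yl]-4'-methoxyflavone
Conditions: (MeO)2P(O)CHN2 (1.5 equiv), KOtBu (1.4 equiv), THF, −78 to 0 °C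
Reagents that add atoms: dimethyl (diazomethyl)phosphonate, COP(=O)(OC)C=[N+]=[N-]
Why: Seyferth–Gilbert homologation (addition of the phosphonate anion, cycloelimination to the diazoalkene, loss of N2 and 1,2-hydrogen shift); the aprotic low-temperature variant is chosen so that no methoxide is present to add to C2'' of the pyranone or to the activated alkyne.

**Step 11**
Reactants: 14 2''-ethynylchromone; 15 Danishefsky's diene
Product: 18 5,7,5'',7''-tetra-O-benzyl ether of the target (4'''-OH free), via cyclohexadiene cycloadduct 16 (not isolated), via aryl trimethylsilyl ether 17 (not isolated)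
Conditions: 15 (4 equiv, in two portions), toluene, 110 °C, sealed tube; then 1 M HCl, THF, 23 °C
Reagents that add atoms: Danishefsky's diene (15), CO/C=C/C(=C)O[Si](C)(C)C
Why: Proposed new method: a thermal normal-electron-demand (4+2) cycloaddition in which the nucleophilic CH2 terminus of the diene bonds to the terminal alkyne carbon (C2'''–C3''') and the methoxy-bearing terminus to the internal carbon (C1'''–C6'''), the alkyne LUMO being lowered by conjugation through C2''=C3'' with the C4'' carbonyl, to give the 1,4-cyclohexadiene 16. The closest known reaction is the cycloaddition of this diene with ethynyl ketones and propiolates, which gives para-hydroxyaryl ketones and esters after acid treatment; here the activation is only vinylogous (through a γ-pyranone), which is the untested part. Ring B'' is closed intermolecularly by two C–C bonds in one, probably asynchronous, event and is then aromatised by 1,4-elimination of methanol (OMe at C6''', H at C3''') to the silyl ether 17, which dilute acid hydrolyses to the phenol. The only new stereocentre (C6''' of 16) is lost on aromatisation, so no stereocontrol is needed. The step needs regioselectivity (oxygen para, not meta, to C1''') and chemoselectivity (alkyne over the two pyranone C2=C3 bonds): the first follows from the polarisation of the alkyne, whose terminal carbon is the electrophilic 1,6-position of the ynenone, and the second from both pyranone double bonds being trisubstituted, donor-substituted by the ring oxygen and unreactive to siloxydienes without a Lewis acid, while the alkyne points away from the crowded C8–C8'' axis.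

**Step 12**
Reactants: 18 5,7,5'',7''-tetra-O-benzyl ether of the target
Product: 19 8-[5,7-dihydroxy-2-(4-hydroxyphenyl)-4-oxo-4H-chromen-8-yl]-5,7-dihydroxy-4'-methoxyflavone (target)
Conditions: BCl3 (12 equiv), pentamethylbenzene (20 equiv), CH2Cl2, −78 °C; MeOH/H2O quench
Reagents that add atoms: none
Why: Lewis-acid cleavage of aryl benzyl ethers with a cation scavenger; pentamethylbenzene should trap the benzyl cations before they C-benzylate the phloroglucinol rings, and the non-chelated 4'-methyl ether is inert to BCl3 at −78 °C.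

**Compound list**
1 | acacetin (5,7-dihydroxy-4'-methoxyflavone) | COc1ccc(cc1)-c1cc(=O)c2c(O)cc(O)cc2o1 | starting material
2 | 5,7-bis(benzyloxy)-4'-methoxyflavone | COc1ccc(cc1)-c1cc(=O)c2c(OCc3ccccc3)cc(OCc3ccccc3)cc2o1 | intermediate
3 | 5,7-bis(benzyloxy)-8-iodo-4'-methoxyflavone | COc1ccc(cc1)-c1cc(=O)c2c(OCc3ccccc3)cc(OCc3ccccc3)c(I)c2o1 | intermediate
4 | 5,7-bis(benzyloxy)-4'-methoxy-8-(4,4,5,5-tetramethyl-1,3,2-dioxaborolan-2-yl)flavone | COc1ccc(cc1)-c1cc(=O)c2c(OCc3ccccc3)cc(OCc3ccccc3)c(B3OC(C)(C)C(C)(C)O3)c2o1 | intermediate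
5 | 2',4',6'-trihydroxyacetophenone | CC(=O)c1c(O)cc(O)cc1O | starting material
6 | 4',6'-bis(benzyloxy)-2'-hydroxyacetophenone | CC(=O)c1c(O)cc(OCc2ccccc2)cc1OCc1ccccc1 | intermediate
7 | 4',6'-bis(benzyloxy)-2'-hydroxy-3'-iodoacetophenone | CC(=O)c1c(O)c(I)c(OCc2ccccc2)cc1OCc1ccccc1 | intermediate
8 | 8-[3-acetyl-4,6-bis(benzyloxy)-2-hydroxyphenyl]-5,7-bis(benzyloxy)-4'-methoxyflavone | COc1ccc(cc1)-c1cc(=O)c2c(OCc3ccccc3)cc(OCc3ccccc3)c(-c3c(O)c(C(C)=O)c(OCc4ccccc4)cc3OCc3ccccc3)c2o1 | intermediate
9 | diethyl oxalate | CCOC(=O)C(=O)OCC | starting material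
10 | ethyl 4-aryl-2,4-dioxobutanoate (aryl = the 2-hydroxy-4,6-bis(benzyloxy)phenyl ring of 8, carrying the flavon-8-yl group at C3) | CCOC(=O)C(=O)CC(=O)c1c(OCc2ccccc2)cc(OCc2ccccc2)c(c1O)-c1c(OCc2ccccc2)cc(OCc2ccccc2)c2c(=O)cc(oc12)-c1ccc(OC)cc1 | intermediate
11 | ethyl 5,7-bis(benzyloxy)-8-[5,7-bis(benzyloxy)-2-(4-methoxyphenyl)-4-oxo-4H-chromen-8-yl]-4-oxo-4H-chromene-2-carboxylate | CCOC(=O)c1cc(=O)c2c(OCc3ccccc3)cc(OCc3ccccc3)c(c2o1)-c1c(OCc2ccccc2)cc(OCc2ccccc2)c2c(=O)cc(oc12)-c1ccc(OC)cc1 | intermediate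
12 | 5,7-bis(benzyloxy)-8-[5,7-bis(benzyloxy)-2-(hydroxymethyl)-4-oxo-4H-chromen-8-yl]-4'-methoxyflavone | OCc1cc(=O)c2c(OCc3ccccc3)cc(OCc3ccccc3)c(c2o1)-c1c(OCc2ccccc2)cc(OCc2ccccc2)c2c(=O)cc(oc12)-c1ccc(OC)cc1 | intermediate
13 | 5,7-bis(benzyloxy)-8-[5,7-bis(benzyloxy)-2-formyl-4-oxo-4H-chromen-8-yl]-4'-methoxyflavone | O=Cc1cc(=O)c2c(OCc3ccccc3)cc(OCc3ccccc3)c(c2o1)-c1c(OCc2ccccc2)cc(OCc2ccccc2)c2c(=O)cc(oc12)-c1ccc(OC)cc1 | intermediate
14 | 5,7-bis(benzyloxy)-8-[5,7-bis(benzyloxy)-2-ethynyl-4-oxo-4H-chromen-8-yl]-4'-methoxyflavone | C#Cc1cc(=O)c2c(OCc3ccccc3)cc(OCc3ccccc3)c(c2o1)-c1c(OCc2ccccc2)cc(OCc2ccccc2)c2c(=O)cc(oc12)-c1ccc(OC)cc1 | intermediate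
15 | Danishefsky's diene ((E)-1-methoxy-3-(trimethylsilyloxy)buta-1,3-diene) | CO/C=C/C(=C)O[Si](C)(C)C | starting material
16 | 8-{5,7-bis(benzyloxy)-2-[6-methoxy-4-(trimethylsilyloxy)cyclohexa-1,4-dien-1-yl]-4-oxo-4H-chromen-8-yl}-5,7-bis(benzyloxy)-4'-methoxyflavone (C6''' unassigned, racemic) | COC1C=C(O[Si](C)(C)C)CC=C1c1cc(=O)c2c(OCc3ccccc3)cc(OCc3ccccc3)c(c2o1)-c1c(OCc2ccccc2)cc(OCc2ccccc2)c2c(=O)cc(oc12)-c1ccc(OC)cc1 | intermediate
17 | 4'''-O-trimethylsilyl-5,7,5'',7''-tetra-O-benzyl ether of the target | C[Si](C)(C)Oc1ccc(cc1)-c1cc(=O)c2c(OCc3ccccc3)cc(OCc3ccccc3)c(c2o1)-c1c(OCc2ccccc2)cc(OCc2ccccc2)c2c(=O)cc(oc12)-c1ccc(OC)cc1 | intermediate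
18 | 8-[5,7-bis(benzyloxy)-2-(4-hydroxyphenyl)-4-oxo-4H-chromen-8-yl]-5,7-bis(benzyloxy)-4'-methoxyflavone (5,7,5'',7''-tetra-O-benzyl ether of the target) | Oc1ccc(cc1)-c1cc(=O)c2c(OCc3ccccc3)cc(OCc3ccccc3)c(c2o1)-c1c(OCc2ccccc2)cc(OCc2ccccc2)c2c(=O)cc(oc12)-c1ccc(OC)cc1 | intermediate
19 | 8-[5,7-dihydroxy-2-(4-hydroxyphenyl)-4-oxo-4H-chromen-8-yl]-5,7-dihydroxy-4'-methoxyflavone (CNP0322111.0) | COc1ccc(-c2cc(=O)c3c(O)cc(O)c(-c4c(O)cc(O)c5c(=O)cc(-c6ccc(O)cc6)oc45)c3o2)cc1 | target

**Step count and risks**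
Total steps: 12. Longest linear sequence: 10 steps (1, 2, 3, 6, 7, 8, 9, 10, 11, 12 from acacetin).

Steps most likely to fail:

1. Step 11. The alkyne is activated only through the pyranone and may react too slowly, so that the diene polymerises on heating or its silyl enol ether adds in Mukaiyama–Michael fashion to C2'' before cycloaddition occurs. Fallback with known chemistry, setting out from 8 and returning at 19: the dianion of 8 (LiN(SiMe3)2, THF, −78 °C) would be C-acylated with 4-(benzyloxy)benzoyl chloride (Baker–Venkataraman-type) to the 1,3-diketone F1. Cyclodehydration (p-TsOH·H2O, toluene, 100 °C) would close ring C'' and give the penta-O-benzyl biflavone F2. BCl3 and pentamethylbenzene at −78 °C would then remove all five benzyl groups and give 19, the ring B methyl ether keeping the two halves distinct.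

2. Step 6. Transmetalation at the di-ortho-oxygenated boronate may be slow, so that protodeboronation of 4 and reductive deiodination of 7 outrun the coupling. Fallback setting out from 7 and returning at 8: protection (MOMCl, iPr2NEt, CH2Cl2) would give the methoxymethyl ether F3. Ullmann homocoupling (Cu powder, DMF, 150 °C) would give the symmetric bis-MOM biaryl F4, and HCl/MeOH the biaryl bis-phenol F5. Acylation of its polyanion with one equivalent of 4-methoxybenzoyl chloride (LiN(SiMe3)2, THF, −78 °C; statistical, unreacted F5 recycled) would give the mono-1,3-diketone F6. Acid cyclodehydration (p-TsOH·H2O, toluene, 100 °C) would then build rings C and B of unit 1 on one half and give 8.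

3. Step 10. The phosphonate anion or tert-butoxide may attack the electrophilic C2'' of the pyranone with ring opening, or the activated terminal alkyne may oligomerise under base. Fallback setting out from 13 and returning at 14: Stork–Zhao olefination (Ph3P=CHI from (iodomethyl)triphenylphosphonium iodide and NaN(SiMe3)2, THF, −78 °C) would give the (Z)-2''-(2-iodovinyl)chromone F7. Anti-elimination of hydrogen iodide with DBU (toluene, 23 to 60 °C) would give 14.

**Further compounds**
F1 | step 11 | 1-[4-(benzyloxy)phenyl]-3-aryl-propane-1,3-dione (aryl = the 2-hydroxy-4,6-bis(benzyloxy)phenyl ring of 8 with the flavon-8-yl group at C3) | O=C(CC(=O)c1ccc(OCc2ccccc2)cc1)c1c(OCc2ccccc2)cc(OCc2ccccc2)c(c1O)-c1c(OCc2ccccc2)cc(OCc2ccccc2)c2c(=O)cc(oc12)-c1ccc(OC)cc1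
F2 | step 11 | 5,7,5'',7'',4'''-penta-O-benzyl ether of the target | c1ccccc1COc1ccc(cc1)-c1cc(=O)c2c(OCc3ccccc3)cc(OCc3ccccc3)c(c2o1)-c1c(OCc2ccccc2)cc(OCc2ccccc2)c2c(=O)cc(oc12)-c1ccc(OC)cc1
F3 | step 6 | 4',6'-bis(benzyloxy)-3'-iodo-2'-(methoxymethoxy)acetophenone | CC(=O)c1c(OCOC)c(I)c(OCc2ccccc2)cc1OCc1ccccc1
F4 | step 6 | 3,3'-diacetyl-4,4',6,6'-tetrakis(benzyloxy)-2,2'-bis(methoxymethoxy)biphenyl | CC(=O)c1c(OCOC)c(c(OCc2ccccc2)cc1OCc1ccccc1)-c1c(OCOC)c(C(C)=O)c(OCc2ccccc2)cc1OCc1ccccc1
F5 | step 6 | 3,3'-diacetyl-4,4',6,6'-tetrakis(benzyloxy)biphenyl-2,2'-diol | CC(=O)c1c(O)c(c(OCc2ccccc2)cc1OCc1ccccc1)-c1c(O)c(C(C)=O)c(OCc2ccccc2)cc1OCc1ccccc1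
F6 | step 6 | mono-[3-(4-methoxyphenyl)-3-oxopropanoyl] analogue of F5 (one acetyl group C-acylated) | COc1ccc(cc1)C(=O)CC(=O)c1c(O)c(c(OCc2ccccc2)cc1OCc1ccccc1)-c1c(O)c(C(C)=O)c(OCc2ccccc2)cc1OCc1ccccc1
F7 | step 10 | 5,7-bis(benzyloxy)-8-{5,7-bis(benzyloxy)-2-[(Z)-2-iodovinyl]-4-oxo-4H-chromen-8-yl}-4'-methoxyflavone | I/C=C\c1cc(=O)c2c(OCc3ccccc3)cc(OCc3ccccc3)c(c2o1)-c1c(OCc2ccccc2)cc(OCc2ccccc2)c2c(=O)cc(oc12)-c1ccc(OC)cc1
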